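**Assumption:** the target SMILES has no stereocentres and no E/Z-capable alkenes, so the molecule is achiral and "single enantiomer" adds no requirement. The only stereo-element in the route is the transient E-chalcone. The route is designed from first principles and has not been run; conditions are typical literature-style choices.

## Retrosynthetic overview

1. Target ⇐ global MOM removal from the 5,7,4',5'-tetra-MOM flavonol 16.
2. The pyranone C ring is formed last, by Algar–Flynn–Oyamada (AFO) oxidative cyclisation of 2'-hydroxychalcone 14.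
3. Chalcone 14 ⇐ Claisen–Schmidt condensation of A-ring acetophenone 6 with B-ring benzaldehyde 13.
4. A ring: the 1,1-dimethylallyl group comes from aromatic Claisen rearrangement of the C2-symmetric 4-O-prenyl phloroacetophenone 3, followed by 4,6-bis-MOM protection.
5. B ring: the vicinal diprenyl unit comes from double Stille prenylation of 2,3-dibromo-4,5-bis(MOM-oxy)benzaldehyde 11, made from 5-bromovanillin.

## Forward route

**Step 1**
Reactants: 1, 2',4',6'-trihydroxyacetophenone; 2, prenyl bromide
Product: 3, 1-[2,6-dihydroxy-4-(3-methylbut-2-en-1-yloxy)phenyl]ethan-1-one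
Conditions: prenyl bromide (1.05 equiv), K2CO3 (1.1 equiv), acetone, reflux, 6 h
Reagents that add atoms: prenyl bromide, CC(C)=CCBr
Why: Williamson etherification occurs at the 4-OH, the only non-chelated and most acidic hydroxyl (para to the acetyl), while the two ortho OH groups are hydrogen-bonded to the ketone.

**Step 2**
Reactants: 3, 4-O-prenyl phloroacetophenone
Product: 4, 1-[2,4,6-trihydroxy-3-(2-methylbut-3-en-2-yl)phenyl]ethan-1-one
Conditions: PhNEt2, 195 °C, sealed tube, Ar, 1–2 h
Reagents that add atoms: none
Why: Aromatic Claisen [3,3] rearrangement with allyl inversion gives the 1,1-dimethylallyl group, and because C3 and C5 of 3 are equivalent by symmetry only one regioisomer can form.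

**Step 3**
Reactants: 4, 3-(1,1-dimethylallyl)phloroacetophenone; 5, chloromethyl methyl ether (MOMCl)
Product: 6, 1-[2-hydroxy-4,6-bis(methoxymethoxy)-3-(2-methylbut-3-en-2-yl)phenyl]ethan-1-one
Conditions: MOMCl (2.2 equiv), i-Pr2NEt (3 equiv), CH2Cl2, 0 °C → rt
Reagents that add atoms: MOMCl, COCCl
Why: O-alkylation takes the free 4-OH and the unhindered 6-OH, while the 2-OH, wedged between the acetyl and the quaternary carbon and locked in the C=O hydrogen bond, stays free (confirm by NOE of both OCH2O groups to H-5).

**Step 4**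
Reactants: 7, 5-bromovanillin; 8, bromine
Product: 9, 2,3-dibromo-4-hydroxy-5-methoxybenzaldehyde (5,6-dibromovanillin)
Conditions: Br2 (1.2 equiv), Fe powder (cat.), NaOAc, AcOH, rt, 5 h
Reagents that add atoms: bromine, BrBr
Why: Electrophilic aromatic bromination goes to the position para to the methoxy group, the most activated open site.

**Step 5**
Reactants: 9, 5,6-dibromovanillin
Product: 10, 2,3-dibromo-4,5-dihydroxybenzaldehyde
Conditions: AlCl3 (2 equiv), pyridine (4.5 equiv), CH2Cl2, reflux, 24 h; aq. HCl work-up
Reagents that add atoms: none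
Why: Chelation-assisted Lewis-acid demethylation of an ortho-hydroxyanisole (aluminium bridging phenoxide and OMe) removes the methyl ether before any acid-sensitive prenyl group is present.

**Step 6**
Reactants: 10, dibromocatechol aldehyde; 5, MOMCl
Product: 11, 2,3-dibromo-4,5-bis(methoxymethoxy)benzaldehyde
Conditions: MOMCl (3 equiv), i-Pr2NEt (4 equiv), DMF, 0 °C → rt
Reagents that add atoms: MOMCl, COCCl
Why: Simple phenol O-alkylation gives base-stable acetal protection that tolerates the Pd coupling, KOH and alkaline peroxide to come.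

**Step 7**
Reactants: 11, dibromo bis-MOM aldehyde; 12, tributyl(3-methylbut-2-en-1-yl)stannane
Product: 13, 4,5-bis(methoxymethoxy)-2,3-bis(3-methylbut-2-en-1-yl)benzaldehyde
Conditions: prenylSnBu3 (3 equiv), Pd(PPh3)4 (10 mol %), degassed DMF, 100 °C, 16 h; aq. KF work-up
Reagents that add atoms: tributyl(prenyl)stannane, CCCC[Sn](CCCC)(CCCC)CC=C(C)C
Why: Double Stille coupling, with the CHO-activated C2–Br reacting first and then C3–Br, where reductive elimination at the less substituted allyl terminus gives the linear prenyl groups.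

**Step 8**
Reactants: 6, A-ring acetophenone; 13, B-ring aldehyde
Product: 14, (E)-1-[2-hydroxy-4,6-bis(methoxymethoxy)-3-(2-methylbut-3-en-2-yl)phenyl]-3-[4,5-bis(methoxymethoxy)-2,3-bis(3-methylbut-2-en-1-yl)phenyl]prop-2-en-1-one
Conditions: KOH (50% aq., 10 equiv), EtOH, 0 °C → rt, 24–48 h, Ar
Reagents that add atoms: none
Why: Claisen–Schmidt aldol condensation gives the thermodynamically favoured E-enone, and MOM ethers and isolated alkenes are inert to hydroxide at rt.

**Step 9**
Reactants: 14, chalcone; 15, hydrogen peroxide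
Product: 16, 3-hydroxy-5,7-bis(methoxymethoxy)-2-[4,5-bis(methoxymethoxy)-2,3-bis(3-methylbut-2-en-1-yl)phenyl]-8-(2-methylbut-3-en-2-yl)-4H-chromen-4-one
Conditions: 30% H2O2 (5 equiv), 2 M aq. NaOH, MeOH/THF, 0 °C → rt, 12 h
Reagents that add atoms: hydrogen peroxide, OO
Why: In the Algar–Flynn–Oyamada reaction HOO⁻ attacks only the enone, the 2'-phenoxide (the only free OH) closes the ring to place the dimethylallyl group at C8, and the dihydroflavonol is oxidised to the flavonol while the unactivated prenyl and vinyl alkenes are untouched.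

**Step 10**
Reactants: 16, tetra-MOM flavonol
Product: 17, Broussoflavonol C, 2-[4,5-dihydroxy-2,3-bis(3-methylbut-2-en-1-yl)phenyl]-3,5,7-trihydroxy-8-(2-methylbut-3-en-2-yl)-4H-chromen-4-one
Conditions: 3 M aq. HCl/MeOH (1:5), 45–50 °C, 1–2 h, Ar; stop at full conversion
Reagents that add atoms: none
Why: Acid-catalysed acetal hydrolysis removes all four MOM groups under mild, brief conditions that should outpace protonation of the trisubstituted prenyl alkenes and the terminal vinyl group.

## Compound list

1 | 2',4',6'-trihydroxyacetophenone | CC(=O)c1c(O)cc(O)cc1O | starting material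
2 | prenyl bromide (1-bromo-3-methylbut-2-ene) | CC(C)=CCBr | starting material
3 | 1-[2,6-dihydroxy-4-(3-methylbut-2-en-1-yloxy)phenyl]ethan-1-one | CC(=O)c1c(O)cc(OCC=C(C)C)cc1O | intermediate
4 | 1-[2,4,6-trihydroxy-3-(2-methylbut-3-en-2-yl)phenyl]ethan-1-one | CC(=O)c1c(O)cc(O)c(C(C)(C)C=C)c1O | intermediate
5 | chloromethyl methyl ether (MOMCl) | COCCl | starting material
6 | 1-[2-hydroxy-4,6-bis(methoxymethoxy)-3-(2-methylbut-3-en-2-yl)phenyl]ethan-1-one | CC(=O)c1c(OCOC)cc(OCOC)c(C(C)(C)C=C)c1O | intermediate
7 | 5-bromovanillin (3-bromo-4-hydroxy-5-methoxybenzaldehyde) | COc1cc(C=O)cc(Br)c1O | starting material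
8 | bromine | BrBr | starting material
9 | 2,3-dibromo-4-hydroxy-5-methoxybenzaldehyde | COc1cc(C=O)c(Br)c(Br)c1O | intermediate
10 | 2,3-dibromo-4,5-dihydroxybenzaldehyde | O=Cc1cc(O)c(O)c(Br)c1Br | intermediate
11 | 2,3-dibromo-4,5-bis(methoxymethoxy)benzaldehyde | COCOc1cc(C=O)c(Br)c(Br)c1OCOC | intermediate
12 | tributyl(3-methylbut-2-en-1-yl)stannane | CCCC[Sn](CCCC)(CCCC)CC=C(C)C | starting material
13 | 4,5-bis(methoxymethoxy)-2,3-bis(3-methylbut-2-en-1-yl)benzaldehyde | COCOc1cc(C=O)c(CC=C(C)C)c(CC=C(C)C)c1OCOC | intermediate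
14 | (E)-2'-hydroxy-4',6'-bis(MOM-oxy)-3'-(1,1-dimethylallyl)-4,5-bis(MOM-oxy)-2,3-diprenylchalcone | C=CC(C)(C)c1c(OCOC)cc(OCOC)c(C(=O)/C=C/c2cc(OCOC)c(OCOC)c(CC=C(C)C)c2CC=C(C)C)c1O | intermediate
15 | hydrogen peroxide | OO | starting material
16 | 3-hydroxy-5,7-bis(MOM-oxy)-2-[4,5-bis(MOM-oxy)-2,3-diprenylphenyl]-8-(1,1-dimethylallyl)-4H-chromen-4-one | C=CC(C)(C)c1c(OCOC)cc(OCOC)c2c(=O)c(O)c(-c3cc(OCOC)c(OCOC)c(CC=C(C)C)c3CC=C(C)C)oc12 | intermediate
17 | Broussoflavonol C | C=CC(C)(C)c1c(O)cc(O)c2c(=O)c(O)c(-c3cc(O)c(O)c(CC=C(C)C)c3CC=C(C)C)oc12 | target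

## Summary

**Total steps:** 10 (A-ring branch 3, B-ring branch 4, convergent end-game 3).

**Longest linear sequence:** 7 steps (5-bromovanillin 7 → 9 → 10 → 11 → 13 → 14 → 16 → 17).

**Three steps most likely to fail**

1. **Step 7, double Stille on the vicinal dibromide.** The second, flanked and electron-rich C3–Br may stall, and some branched (γ) coupling is possible. Fallback: install the C3 prenyl by aromatic Claisen instead. Start from 2-bromo-4,5-dihydroxybenzaldehyde, make the 4-O-(1,1-dimethylpropargyl) ether, reduce with Lindlar catalyst to the 1,1-dimethylallyl ether, and rearrange into the only free ortho site (C3). This leaves one aldehyde-activated C2–Br for a single prenyl coupling.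

2. **Step 9, AFO cyclisation.** A 6'-alkoxy chalcone with an ortho-substituted B ring can divert to the aurone or give low conversion. Fallback: build the flavone first and oxidise C3 afterwards. Oxidise 13 to the benzoic acid (Pinnick), esterify with 6, carry out Baker–Venkataraman rearrangement and cyclodehydration to the flavone, then C3-lithiation (LDA, −78 °C), B(OMe)3 and H2O2 to give 16.

3. **Step 10, acidic global MOM removal.** The 3'-prenyl/4'-OH pair can cyclise to a 2,2-dimethylchroman, or the alkenes can hydrate, before the hindered 7-OMOM is cleaved. Fallback: change the protecting-group strategy to SEM ethers (SEMCl in Steps 3 and 6) and finish with a fluoride-mediated, non-acidic global deprotection (TBAF, DMPU, about 60 °C).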